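3 questions stand for midnight and dusk, and the readings of amber and red are what I have to answer them with.

| setting | amber | red | midnight | dusk |
|---|---|---|---|---|
| starting material | 0.020 M | 0.020 M | 0.020 M | 0.020 M |
| reagent | 0.90 equiv (fed, over 5.0 min) | 0.90 equiv (fed, over 5.0 min) | 0.900 equiv (fed, over 5.0 min) | 0.900 equiv (fed, over 5.0 min) |
| free catalyst | 0.4 mol% | 0.71 mol% | 0.3 mol% | 0.5 mol% |
| temperature | −32 °C | −16 °C |  |  |
| remark | run made earlier | run made earlier | at −10 °C throughout | at −40 °C until 1.5 min, from then on at −10 °C |
| time |  |  | 5.0 min | 5.0 min |

amber run (percent of the starting material charged)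

| time / min | product / % |
|---|---|
| 0.200 | 1.0 |
| 0.333 | 0.5 |
| 0.500 | 1.2 |
| 0.667 | 4.3 |
| 1.00 | 7.0 |
| 1.50 | 12.4 |
| 2.50 | 25.0 |

red run (percent of the starting material charged)

| time / s | product / % |
|---|---|
| 10.0 | 1.1 |
| 12.0 | 1.5 |
| 20.0 | 4.1 |
| 30.0 | 6.1 |
| 50.0 | 12.7 |

(standard deviation of a reading: 0.5 percentage points)

- the winner by amount of product, in percent of the starting material charged; "neither" if no more than 2 percentage points parts them (midnight / dusk / neither)
- how much product is there at the end, in percent of the starting material charged: midnight
- how much product is there at the end, in percent of the starting material charged: dusk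



1. I start with the main step, starting material and reagent giving product as fast as reagent arrives. The reagent comes in at 0.180 min⁻¹ of the starting material charged, which is the feed rate, reagent equivalents over dosing time, so at this step my line for product ends at 90.0% and the reagent is on paper the limiting reagent.

2. Next I add the catalyst's delay, reading the feed lag as clock time minus product over feed rate. Amber's last reading gives 1.11 min and red's gives 0.128 min, readings 0.938 of a power of ten apart. I assume the lag goes inversely with loading and take no credit for −10 °C being warmer than red, so midnight's lag is 0.302 min and its product 84.6%.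

3. Dusk adds a cold start at −40 °C, colder than amber, where the lag was already 1.11 min. I expect 27.0% of feed to wait unreacted until the warming and then be used, so I charge dusk the warm lag of 0.181 min, which gives 86.7%. My reckoning therefore puts dusk ahead by 2.1 percentage points, though these readings stop at 2.50 min at the latest, so the second half of the feed is extrapolated.

The forecast names dusk, with 77% for midnight and 80% for dusk, and adds “The gap is small, and the catalyst order is assumed.”

The flask gives 35.3% for midnight and 56.8% for dusk, so dusk wins.

    starting material + free catalyst → catalyst intermediate A (k = 66.0 M⁻¹ s⁻¹, Ea = 41.0 kJ mol⁻¹)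
    reagent + catalyst intermediate A ⇌ catalyst intermediate B (K = 92.0 M⁻¹, k = 150 M⁻¹ s⁻¹, Ea = 38.0 kJ mol⁻¹, ΔH = 24.0 kJ mol⁻¹)
    catalyst intermediate B → catalyst intermediate C (k = 6.80 s⁻¹, Ea = 59.0 kJ mol⁻¹)
    catalyst intermediate C → free catalyst + product (k = 45.0 s⁻¹, Ea = 55.0 kJ mol⁻¹)
    2 starting material → homo dimer (k = 0.0530 M⁻¹ s⁻¹, Ea = 46.0 kJ mol⁻¹)
    (constants at −40 °C)

Midnight's product over the feed rate is 1.96 min of feed in 5.0 min; it ends with 0% of the charged starting material and 61% of the charged reagent left, and with 64.7% of the starting material as homo dimer, each dimer counting as two starting material. The neighbouring flask, midnight with 0.540 equiv reagent, has a feed rate of 0.108 min⁻¹, lower than midnight's, so its line ends at 54.0%. The neighbouring flask gives 29.6%, which is 2.74 min of feed, with 0.015% of the charged starting material and 45% of the charged reagent left, and with 70.4% of the starting material as homo dimer.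

(The data stem from a simulated flask for an exercise, and the scatter is random.)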